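**Retrosynthetic overview** (positions in labdane numbering, C1–C20)
1. Target ⇐ methylenation (C17) of the C8 ketone of an 11-acetoxy-8-oxo precursor.
2. That β-acetoxy ketone ⇐ Lewis-acid semipinacol ring expansion of a trans-epoxide on a tertiary cyclopentanol: C10 shifts from C8 to C9, the five-membered ring becomes ring B, and C9 and C11 are fixed stereospecifically.
3. Epoxy alcohol ⇐ reagent-controlled Shi epoxidation ⇐ cross-metathesis of a 1-vinyl-trans-hydrindan-1-ol with methyl (2E)-3-methylhexa-2,5-dienoate (allylcopper + methyl but-2-ynoate).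
4. trans-Hydrindanone ⇐ ring-closing metathesis/hydrogenation ⇐ catalytic enantioselective conjugate reverse prenylation and enolate allylation of 2-methylcyclopent-2-en-1-one (sets C5, then C10).
5. Ring order: five-membered ring (bought) → ring A (metathesis) → ring B (ring expansion of the five-membered ring).

Assumption: commercial Grignard solutions (prenyl-, vinyl-, allylmagnesium halide) are taken as purchasable starting materials.

**Route**

Step 1
Reactants: 1 (3-methylbut-2-en-1-yl)magnesium chloride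
Product: 2 trimethyl(3-methylbut-2-en-1-yl)silane
Conditions: Me3SiCl, THF, 0 → 23 °C
Reagents that add atoms: chlorotrimethylsilane, C[Si](C)(C)Cl
Why: Silylation of an allylic Grignard reagent, in which the bulky silicon electrophile bonds to the unhindered primary terminus and gives the linear prenylsilane; no stereocentre is formed.

Step 2
Reactants: 2 trimethyl(3-methylbut-2-en-1-yl)silane; 3 2-methylcyclopent-2-en-1-one; 4 3-bromoprop-1-ene
Product: 7 (2S,3S)-2-methyl-3-(2-methylbut-3-en-2-yl)-2-(prop-2-en-1-yl)cyclopentan-1-one, via silyl enol ether 5 (not isolated), via lithium enolate 6 (not isolated)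
Conditions: chiral IDPi Brønsted acid (N-triflyl imidodiphosphorimidate built from 3,3′-diaryl-BINOL, the antipode giving (3S)-5; 2 mol %), 2 (1.5 equiv), toluene, −60 °C; then MeLi, THF, 0 °C; then 4, DMPU, −78 → 0 °C
Reagents that add atoms: none
Why: Proposed new method: the IDPi acid is silylated by 2 and the silylium–IDPi ion pair O-silylates enone 3 to a siloxyallyl cation held in the confined chiral anion; 2 then attacks the β-carbon through its γ-carbon (SE2′, Hosomi–Sakurai conjugate allylation) on the exposed enantioface, making the C4–C5 bond and the C5 stereocentre, and loss of Me3Si+ from the β-silyl cation regenerates the catalyst and leaves regiodefined enol silane 5; MeLi unmasks enolate 6, which is allylated anti to the bulky tertiary group to set the C10 quaternary centre (regiospecific enolate alkylation); the closest known reactions are IDPi-catalysed Hosomi–Sakurai allylation of aldehydes, IDPi-catalysed Mukaiyama–Michael additions, and the racemic TiCl4-mediated conjugate addition of prenylsilanes to enones.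

Step 3
Reactants: 7 (2S,3S)-2-methyl-3-(2-methylbut-3-en-2-yl)-2-(prop-2-en-1-yl)cyclopentan-1-one
Product: 9 (3aS,7aS)-4,4,7a-trimethyloctahydro-1H-inden-1-one, via hexahydroindenone 8 (not isolated)
Conditions: second-generation Grubbs catalyst (3 mol %), CH2Cl2, 40 °C; then Pd/C, H2 (1 atm), EtOAc, 23 °C
Reagents that add atoms: none
Why: Ring-closing olefin metathesis joins the trans-disposed allyl and 1,1-dimethylallyl arms into ring A (trans-fused, gem-dimethyl effect helps closure), and the heterogeneous hydrogenation saturates the only C=C bond without touching the ketone or any stereocentre.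

Step 4
Reactants: 9 (3aS,7aS)-4,4,7a-trimethyloctahydro-1H-inden-1-one; 10 ethenylmagnesium bromide
Product: 11 (1R,3aS,7aS)-1-ethenyl-4,4,7a-trimethyloctahydro-1H-inden-1-ol
Conditions: CeCl3, THF, −78 → 0 °C; H2O work-up
Reagents that add atoms: none
Why: Organocerium 1,2-addition suppresses enolisation of the hindered ketone, and attack on the face opposite the angular methyl group (as in 17-keto steroids) sets the (1R) carbinol.

Step 5
Reactants: 12 prop-2-en-1-ylmagnesium bromide; 13 methyl but-2-ynoate
Product: 16 methyl (2E)-3-methylhexa-2,5-dienoate, via allylcopper 14 (not isolated), via alkenylcopper 15 (not isolated)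
Conditions: CuBr·SMe2 (1.1 equiv), THF, −78 °C; 13, −78 °C; AcOH quench at −78 °C
Reagents that add atoms: none
Why: syn-Carbocupration of the ynoate places allyl and copper cis, and stereoretentive protonation of the alkenylcopper at −78 °C gives the (E)-enoate with the chain trans to the ester.

Step 6
Reactants: 11 (1R,3aS,7aS)-1-ethenyl-4,4,7a-trimethyloctahydro-1H-inden-1-ol; 16 methyl (2E)-3-methylhexa-2,5-dienoate
Product: 17 methyl (2E,5E)-6-[(1R,3aS,7aS)-1-hydroxy-4,4,7a-trimethyloctahydro-1H-inden-1-yl]-3-methylhexa-2,5-dienoate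
Conditions: 16 (3 equiv), second-generation Hoveyda–Grubbs catalyst (5 mol %), 1,4-benzoquinone (10 mol %), CH2Cl2, 40 °C
Reagents that add atoms: none
Why: Olefin cross-metathesis exchanges the two terminal alkenes with loss of ethene; the trisubstituted enoate alkene stays out of the cycle, the free allylic hydroxyl is tolerated, the new disubstituted alkene forms E under thermodynamic control, and benzoquinone suppresses isomerisation of the skipped diene.

Step 7
Reactants: 17 methyl (2E,5E)-6-[(1R,3aS,7aS)-1-hydroxy-4,4,7a-trimethyloctahydro-1H-inden-1-yl]-3-methylhexa-2,5-dienoate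
Product: 18 methyl (2E)-4-{(2S,3R)-3-[(1S,3aS,7aS)-1-hydroxy-4,4,7a-trimethyloctahydro-1H-inden-1-yl]oxiran-2-yl}-3-methylbut-2-enoate
Conditions: L-fructose-derived Shi ketone (30 mol %), KHSO5 (Oxone), K2CO3, Bu4NHSO4, MeCN–CH2(OMe)2–aq. Na2B4O7 buffer, 0 °C
Reagents that add atoms: potassium peroxymonosulfate, [K+].[O-]S(=O)(=O)OO
Why: Shi asymmetric epoxidation: the chiral dioxirane delivers oxygen through a spiro transition state to the electron-rich E-alkene only (the enoate is too electron-poor), and the L-fructose-derived catalyst selects the face that gives the (2S,3R)-oxirane, fixing C11 as (S) and C9 in the configuration that is inverted in step 8.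

Step 8
Reactants: 18 methyl (2E)-4-{(2S,3R)-3-[(1S,3aS,7aS)-1-hydroxy-4,4,7a-trimethyloctahydro-1H-inden-1-yl]oxiran-2-yl}-3-methylbut-2-enoate
Product: 20 methyl (2E,5S)-5-(acetyloxy)-3-methyl-5-[(1S,4aS,8aS)-5,5,8a-trimethyl-2-oxodecahydronaphthalen-1-yl]pent-2-enoate, via hydroxy ketone 19 (not isolated)
Conditions: BF3·OEt2 (1.2 equiv), CH2Cl2, −78 °C; then pyridine, Ac2O, DMAP, −78 → 0 °C
Reagents that add atoms: acetic anhydride, CC(=O)OC(C)=O
Why: Epoxy alcohol semipinacol rearrangement (Lewis-acid-promoted 1,2-alkyl shift with ring expansion): the C8–C10 bond, antiperiplanar to the breaking C9–O bond, migrates to C9 with inversion there and retention at C10 and C11, turning the cyclopentanol into the cyclohexanone of ring B with C9 (S) and C11 (S); the quaternary carbon should migrate rather than C7 because of its higher migratory aptitude and because the competing rotamer wedges the oxirane substituent between C7 and C10; the freed C11 alcohol is acetylated in the same flask (DMAP-catalysed acylation).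

Step 9
Reactants: 20 methyl (2E,5S)-5-(acetyloxy)-3-methyl-5-[(1S,4aS,8aS)-5,5,8a-trimethyl-2-oxodecahydronaphthalen-1-yl]pent-2-enoate
Product: 21 methyl (2E,5S)-5-(acetyloxy)-3-methyl-5-[(1S,4aS,8aS)-5,5,8a-trimethyl-2-methylidenedecahydronaphthalen-1-yl]pent-2-enoate
Conditions: Zn, CH2Br2, TiCl4, THF–CH2Cl2, 0 → 23 °C
Reagents that add atoms: dibromomethane, BrCBr
Why: Takai–Lombardo methylenation: the non-basic zinc/titanium methylene reagent olefinates ketones but not esters, so the hindered C8 ketone becomes the exocyclic methylene without β-elimination of the acetate, epimerisation at C9 or attack on the acetate and enoate; no new stereocentre.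

**Compound list**
1 | (3-methylbut-2-en-1-yl)magnesium chloride | CC(C)=CC[Mg]Cl | starting material
2 | trimethyl(3-methylbut-2-en-1-yl)silane | CC(C)=CC[Si](C)(C)C | intermediate
3 | 2-methylcyclopent-2-en-1-one | CC1=CCCC1=O | starting material
4 | 3-bromoprop-1-ene | C=CCBr | starting material
5 | trimethyl{[(3S)-2-methyl-3-(2-methylbut-3-en-2-yl)cyclopent-1-en-1-yl]oxy}silane | C=CC(C)(C)[C@@H]1CCC(O[Si](C)(C)C)=C1C | intermediate (not isolated)
6 | lithium (3S)-2-methyl-3-(2-methylbut-3-en-2-yl)cyclopent-1-en-1-olate | C=CC(C)(C)[C@@H]1CCC(O[Li])=C1C | intermediate (not isolated)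
7 | (2S,3S)-2-methyl-3-(2-methylbut-3-en-2-yl)-2-(prop-2-en-1-yl)cyclopentan-1-one | O=C1CC[C@@H](C(C)(C)C=C)[C@]1(C)CC=C | intermediate
8 | (3aS,7aS)-4,4,7a-trimethyl-2,3,3a,4,7,7a-hexahydro-1H-inden-1-one | O=C1CC[C@H]2C(C)(C)C=CC[C@]12C | intermediate (not isolated)
9 | (3aS,7aS)-4,4,7a-trimethyloctahydro-1H-inden-1-one | O=C1CC[C@H]2C(C)(C)CCC[C@]12C | intermediate
10 | ethenylmagnesium bromide | C=C[Mg]Br | starting material
11 | (1R,3aS,7aS)-1-ethenyl-4,4,7a-trimethyloctahydro-1H-inden-1-ol | C=C[C@]1(O)CC[C@H]2C(C)(C)CCC[C@]12C | intermediate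
12 | prop-2-en-1-ylmagnesium bromide | C=CC[Mg]Br | starting material
13 | methyl but-2-ynoate | CC#CC(=O)OC | starting material
14 | prop-2-en-1-ylcopper | C=CC[Cu] | intermediate (not isolated)
15 | [(2Z)-1-methoxy-3-methyl-1-oxohexa-2,5-dien-2-yl]copper | [Cu]/C(C(=O)OC)=C(/C)CC=C | intermediate (not isolated)
16 | methyl (2E)-3-methylhexa-2,5-dienoate | COC(=O)/C=C(C)/CC=C | intermediate
17 | methyl (2E,5E)-6-[(1R,3aS,7aS)-1-hydroxy-4,4,7a-trimethyloctahydro-1H-inden-1-yl]-3-methylhexa-2,5-dienoate | COC(=O)/C=C(C)/C/C=C/[C@]1(O)CC[C@H]2C(C)(C)CCC[C@]12C | intermediate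
18 | methyl (2E)-4-{(2S,3R)-3-[(1S,3aS,7aS)-1-hydroxy-4,4,7a-trimethyloctahydro-1H-inden-1-yl]oxiran-2-yl}-3-methylbut-2-enoate | COC(=O)/C=C(C)/C[C@@H]1O[C@H]1[C@]2(O)CC[C@H]3C(C)(C)CCC[C@]23C | intermediate
19 | methyl (2E,5S)-5-hydroxy-3-methyl-5-[(1S,4aS,8aS)-5,5,8a-trimethyl-2-oxodecahydronaphthalen-1-yl]pent-2-enoate | O=C1CC[C@H]2C(C)(C)CCC[C@]2(C)[C@H]1[C@H](C/C(C)=C/C(=O)OC)O | intermediate (not isolated)
20 | methyl (2E,5S)-5-(acetyloxy)-3-methyl-5-[(1S,4aS,8aS)-5,5,8a-trimethyl-2-oxodecahydronaphthalen-1-yl]pent-2-enoate | O=C1CC[C@H]2C(C)(C)CCC[C@]2(C)[C@H]1[C@H](C/C(C)=C/C(=O)OC)OC(C)=O | intermediate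
21 | methyl (2E,5S)-5-(acetyloxy)-3-methyl-5-[(1S,4aS,8aS)-5,5,8a-trimethyl-2-methylidenedecahydronaphthalen-1-yl]pent-2-enoate | C=C1CC[C@H]2C(C)(C)CCC[C@]2(C)[C@H]1[C@H](C/C(C)=C/C(=O)OC)OC(C)=O | target

**Step count and risks**

Total steps: 9. Longest linear sequence: 8 (steps 1, 2, 3, 4, 6, 7, 8, 9).

The three steps most likely to fail are steps 2, 6 and 8.

Step 2, the new reaction, may suffer from low turnover, because a quaternary–tertiary C–C bond must form inside a confined ion pair, or from insufficient enantioselectivity. The fallback sets out from 2 and 3 and uses known chemistry only. The stoichiometric TiCl4-mediated Hosomi–Sakurai reaction (CH2Cl2, −78 °C) gives racemic trans-2-methyl-3-(2-methylbut-3-en-2-yl)cyclopentan-1-one F1. Thermodynamic silylation (Me3SiCl, NaI, Et3N, MeCN) gives racemic 5, which is taken through the MeLi/allyl bromide alkylation and step 3 to racemic 9. Reduction with NaBH4 gives the racemic alcohol. Lipase-catalysed acetylation (a lipase chosen by screening for the (1R) acetate, vinyl acetate, 40 °C) is expected to leave (1S,3aS,7aS)-4,4,7a-trimethyloctahydro-1H-inden-1-ol F2 untouched and to convert its enantiomer into (1R,3aR,7aR)-4,4,7a-trimethyloctahydro-1H-inden-1-yl acetate F3. After separation, Dess–Martin oxidation of the alcohol returns enantiopure 9, where the route is rejoined.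

Step 6 may fail because the vinyl group sits on a carbinol flanked by a quaternary carbon, and the skipped diene of 16 can isomerise. The fallback sets out from 9 and builds the same E-alkene by cross-coupling. Ethynylmagnesium bromide with CeCl3 gives (1R,3aS,7aS)-1-ethynyl-4,4,7a-trimethyloctahydro-1H-inden-1-ol F4. Hydrostannation (Bu3SnH, PdCl2(PPh3)2) gives (1R,3aS,7aS)-4,4,7a-trimethyl-1-[(E)-2-(tributylstannyl)ethenyl]octahydro-1H-inden-1-ol F5. Stille coupling (Pd(PPh3)4, DMF) with methyl (2E)-4-bromo-3-methylbut-2-enoate F6, made from methyl 3-methylbut-2-enoate by NBS bromination with separation of the E isomer, gives 17, where the route is rejoined.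

Step 8 may fail through a mismatched epoxidation upstream, opening of the oxirane at C11, competing migration of C7, or elimination during the in-flask acetylation. The fallback sets out from 11, runs the ring expansion on the simpler vinyl system, and sets C11 afterwards by a catalyst-controlled aldol reaction. It does not remove the C7-migration risk, since it uses the same type of shift.
- Hydroxyl-directed epoxidation (VO(acac)2, t-BuOOH) gives (1S,3aS,7aS)-4,4,7a-trimethyl-1-[(2R)-oxiran-2-yl]octahydro-1H-inden-1-ol F7. The oxirane epimer is tolerated because C9 becomes epimerisable.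
- BF3·OEt2 ring expansion and K2CO3/MeOH equilibration give (1S,4aS,8aS)-1-(hydroxymethyl)-5,5,8a-trimethyloctahydronaphthalen-2(1H)-one F8.
- Zn/CH2Br2/TiCl4 methylenation gives [(1S,4aS,8aS)-5,5,8a-trimethyl-2-methylidenedecahydronaphthalen-1-yl]methanol F9.
- Dess–Martin oxidation gives (1S,4aS,8aS)-5,5,8a-trimethyl-2-methylidenedecahydronaphthalene-1-carbaldehyde F10.
- A vinylogous Mukaiyama aldol addition of [(1-methoxy-3-methylbuta-1,3-dien-1-yl)oxy]trimethylsilane F11 (from methyl 3-methylbut-2-enoate, LiN(i-Pr)2, Me3SiCl), run with SiCl4 and a chiral bisphosphoramide at −78 °C, gives methyl (2E,5S)-5-hydroxy-3-methyl-5-[(1S,4aS,8aS)-5,5,8a-trimethyl-2-methylidenedecahydronaphthalen-1-yl]pent-2-enoate F12.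
- Acetylation (Ac2O, DMAP, pyridine) gives 21, where the route is rejoined.

**Further compounds**
F1 | step 2 | rac-(2S,3R)-2-methyl-3-(2-methylbut-3-en-2-yl)cyclopentan-1-one (racemate, one enantiomer drawn) | O=C1CC[C@@H](C(C)(C)C=C)[C@@H]1C
F2 | step 2 | (1S,3aS,7aS)-4,4,7a-trimethyloctahydro-1H-inden-1-ol | O[C@H]1CC[C@H]2C(C)(C)CCC[C@]12C
F3 | step 2 | (1R,3aR,7aR)-4,4,7a-trimethyloctahydro-1H-inden-1-yl acetate | CC(=O)O[C@@H]1CC[C@@H]2C(C)(C)CCC[C@@]12C
F4 | step 6 | (1R,3aS,7aS)-1-ethynyl-4,4,7a-trimethyloctahydro-1H-inden-1-ol | C#C[C@]1(O)CC[C@H]2C(C)(C)CCC[C@]12C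
F5 | step 6 | (1R,3aS,7aS)-4,4,7a-trimethyl-1-[(E)-2-(tributylstannyl)ethenyl]octahydro-1H-inden-1-ol | CCCC[Sn](CCCC)(CCCC)/C=C/[C@]1(O)CC[C@H]2C(C)(C)CCC[C@]12C
F6 | step 6 | methyl (2E)-4-bromo-3-methylbut-2-enoate | COC(=O)/C=C(C)/CBr
F7 | step 8 | (1S,3aS,7aS)-4,4,7a-trimethyl-1-[(2R)-oxiran-2-yl]octahydro-1H-inden-1-ol | C1O[C@H]1[C@]2(O)CC[C@H]3C(C)(C)CCC[C@]23C
F8 | step 8 | (1S,4aS,8aS)-1-(hydroxymethyl)-5,5,8a-trimethyloctahydronaphthalen-2(1H)-one | O=C1CC[C@H]2C(C)(C)CCC[C@]2(C)[C@H]1CO
F9 | step 8 | [(1S,4aS,8aS)-5,5,8a-trimethyl-2-methylidenedecahydronaphthalen-1-yl]methanol | C=C1CC[C@H]2C(C)(C)CCC[C@]2(C)[C@H]1CO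
F10 | step 8 | (1S,4aS,8aS)-5,5,8a-trimethyl-2-methylidenedecahydronaphthalene-1-carbaldehyde | C=C1CC[C@H]2C(C)(C)CCC[C@]2(C)[C@H]1C=O
F11 | step 8 | [(1-methoxy-3-methylbuta-1,3-dien-1-yl)oxy]trimethylsilane | COC(O[Si](C)(C)C)=CC(C)=C
F12 | step 8 | methyl (2E,5S)-5-hydroxy-3-methyl-5-[(1S,4aS,8aS)-5,5,8a-trimethyl-2-methylidenedecahydronaphthalen-1-yl]pent-2-enoate | C=C1CC[C@H]2C(C)(C)CCC[C@]2(C)[C@H]1[C@H](C/C(C)=C/C(=O)OC)O
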